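**Retrosynthetic overview**
- Numbering: the eudesmanolide half is unprimed (ring-fusion carbons C5 and C10, lactone C12–O–C8, spiro carbon C11, its ring methylene C13). The elemane half is primed (quaternary C10′, ring CH carbons C5′ and C7′, ring CH2 C6′ between them, and C11′–C13′ as the three-carbon unit on C7′).
- Last disconnection: the dihydropyran (O–C11 and C13–C13′) opens by a retro oxa-Diels–Alder reaction to an elemane 2-substituted acrolein and 5-epi-isoalantolactone.
- Feature that carries the strategy: in the elemane cyclohexane (C5′–C10′), C7′ bears a propen-2-yl-type C3 unit beside the unsubstituted C6′. This is the pattern left when a C6′ aldehyde adds to a prenyl alkene with an allylic hydrogen shift, so C6′–C7′ is cut (carbonyl-ene) and the extra C6′ oxygen is removed afterwards.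
- The ene aldehyde comes from geraniol and 3-(benzyloxy)propanoic acid by an enantioselective Ireland–Claisen rearrangement (C5′, C10′). The lactone partner comes from isoalantolactone by C5 epimerisation through its 15-nor-4-ketone.
- Ring order: the decalin and lactone rings are taken from isoalantolactone, the elemane cyclohexane is closed in the ene step, and the dihydropyran is formed last.

Key step: step 8

Assumption: the (S,S)-configured diazaborolidine bromide controller is taken to deliver the (2R,3R) acid 5. The sense of induction is checked on 5 and, should it be the opposite, the (R,R)-controller is used with nothing else changed.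

**Step 1**
Reactants: 1 geraniol; 2 3-(benzyloxy)propanoic acid
Product: 3 (2E)-3,7-dimethylocta-2,6-dien-1-yl 3-(benzyloxy)propanoate
Conditions: DCC, DMAP (cat.), CH2Cl2, 0 °C → rt
Reagents that add atoms: none
Why: Steglich esterification joins the allylic alcohol and the acid under neutral conditions that leave the E-trisubstituted alkene and the benzyl ether untouched, and no stereocentre is formed.

**Step 2**
Reactants: 3 geranyl 3-(benzyloxy)propanoate
Product: 5 (2R,3R)-2-[(benzyloxy)methyl]-3-ethenyl-3,7-dimethyloct-6-enoic acid, via boron ketene acetal 4 (not isolated)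
Conditions: (4S,5S)-2-bromo-4,5-diphenyl-1,3-bis{[3,5-bis(trifluoromethyl)phenyl]sulfonyl}-1,3,2-diazaborolidine (1.3 equiv), i-Pr2NEt, CH2Cl2, −78 °C; then −20 → 4 °C; aqueous work-up
Reagents that add atoms: none
Why: In this enantioselective Ireland–Claisen rearrangement, soft enolisation in CH2Cl2 with the hindered amine should give the ketene acetal with CH2OBn cis to O–B; its chair [3,3] shift (E-alkene, homoprenyl chain equatorial, methyl axial) sets the C5′/C10′ relationship, and the C2-symmetric bis-sulfonamide ligand shields one enolate face and so fixes the absolute configuration of both centres.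

**Step 3**
Reactants: 5 Claisen acid
Product: 6 methyl (2R,3R)-2-[(benzyloxy)methyl]-3-ethenyl-3,7-dimethyloct-6-enoate
Conditions: MeI, K2CO3, DMF, rt
Reagents that add atoms: iodomethane CI
Why: SN2 O-alkylation of the carboxylate gives the methyl ester without touching the hindered α-stereocentre.

**Step 4**
Reactants: 6 methyl ester
Product: 7 (3R,4R)-3-[(benzyloxy)methyl]-4-ethenyl-2,4,8-trimethylnon-7-en-2-ol
Conditions: MeLi (4 equiv), CeCl3, THF, −78 → 0 °C; aq. NH4Cl
Reagents that add atoms: methyllithium [Li]C
Why: Double 1,2-addition of the weakly basic organocerium reagent turns the ester into the tertiary carbinol (C4′ with its two methyls) while avoiding enolisation, which would epimerise C5′ or expel benzyloxide.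

**Step 5**
Reactants: 7 tertiary alcohol
Product: 8 {[(3R,4R)-3-[(benzyloxy)methyl]-4-ethenyl-2,4,8-trimethylnon-7-en-2-yl]oxy}triethylsilane
Conditions: TESOTf, 2,6-lutidine, CH2Cl2, −78 → 0 °C
Reagents that add atoms: triethylsilyl trifluoromethanesulfonate CC[Si](CC)(CC)OS(=O)(=O)C(F)(F)F
Why: Silylation with the silyl triflate and a hindered pyridine base is the standard way to cap a congested tertiary alcohol.

**Step 6**
Reactants: 8 benzyl ether
Product: 9 (2R,3R)-3-ethenyl-3,7-dimethyl-2-[2-(triethylsilyloxy)propan-2-yl]oct-6-en-1-ol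
Conditions: lithium 4,4′-di-tert-butylbiphenylide, THF, −78 °C; aq. NH4Cl at −78 °C
Reagents that add atoms: none
Why: Reductive debenzylation by electron transfer from the arene radical anion cleaves only the benzylic C–O bond, the isolated alkenes and the silyl ether being inert, and the cold quench prevents O-to-O silyl migration in the lithium alkoxide.

**Step 7**
Reactants: 9 primary alcohol
Product: 10 (2S,3R)-3-ethenyl-3,7-dimethyl-2-[2-(triethylsilyloxy)propan-2-yl]oct-6-enal
Conditions: Dess–Martin periodinane, NaHCO3, CH2Cl2, 0 °C → rt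
Reagents that add atoms: none
Why: Buffered Dess–Martin oxidation gives the hindered β-silyloxy aldehyde under neutral conditions that cause neither epimerisation at C5′ nor elimination of silanol.

**Step 8**
Reactants: 10 ene aldehyde
Product: 11 (1R,2R,3R,6R)-3-ethenyl-3-methyl-6-(prop-1-en-2-yl)-2-[2-(triethylsilyloxy)propan-2-yl]cyclohexan-1-ol
Conditions: Me2AlCl (1.5 equiv), CH2Cl2, −78 → −40 °C; cold 1 M HCl
Reagents that add atoms: none
Why: Me2AlCl binds the aldehyde oxygen and the prenyl alkene attacks the activated carbonyl through C7′ while a hydrogen of an alkene methyl group passes to oxygen in a concerted, asynchronous ene process, after which the aluminium alkoxide loses methane so that no protic acid is set free. The closest known reaction type is the Lewis-acid type 1 intramolecular carbonyl-ene cyclisation of citronellal to isopulegol. The cyclohexane is closed by C6′–C7′ bond formation through a chair transition state in which each reacting π bond keeps one terminus outside the new ring (the analogue of a 6-exo closure). C7′ is set by the alkene lying equatorial on that chair and C6′ by the complexed carbonyl lying equatorial, both enforced by the equatorial C5′ silyloxypropyl group and by the axial C10′ methyl, which would clash with an axial C=O–Al unit; C6′ is removed later, so only the C7′ result is needed. The step needs chemoselectivity for the prenyl alkene, which the substrate secures because the C10′ vinyl group has no allylic hydrogen and cannot reach C6′ through an unstrained ring, and it needs the tertiary silyl ether to survive, which the low temperature and the proton-scavenging Lewis acid favour.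

**Step 9**
Reactants: 11 cyclohexanol
Product: 12 O-[(1R,2R,3R,6R)-3-ethenyl-3-methyl-6-(prop-1-en-2-yl)-2-[2-(triethylsilyloxy)propan-2-yl]cyclohexyl] O-phenyl carbonothioate
Conditions: PhOC(S)Cl, pyridine, DMAP (cat.), CH2Cl2, 0 → 40 °C
Reagents that add atoms: O-phenyl chlorothionoformate ClC(=S)Oc1ccccc1
Why: Acylation with the chlorothionoformate (first half of a Barton–McCombie deoxygenation) needs no alkoxide, so the neighbouring tertiary silyl ether cannot migrate to the C6′ oxygen.

**Step 10**
Reactants: 12 thionocarbonate
Product: 13 triethyl({2-[(1S,2R,5S)-2-ethenyl-2-methyl-5-(prop-1-en-2-yl)cyclohexyl]propan-2-yl}oxy)silane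
Conditions: Bu3SnH (0.3 M), AIBN (cat.), toluene, 90 °C
Reagents that add atoms: none
Why: Barton–McCombie radical deoxygenation removes the C6′ oxygen, the high stannane concentration trapping the secondary radical before a homoallyl 1,2-alkenyl shift, and C5′ and C7′ are not involved.

**Step 11**
Reactants: 13 deoxygenated cyclohexane
Product: 15 2-[(1S,3S,4R)-4-ethenyl-4-methyl-3-[2-(triethylsilyloxy)propan-2-yl]cyclohexyl]prop-2-enal, via allylic alcohol 14 (not isolated)
Conditions: SeO2 (0.5 equiv), t-BuOOH, CH2Cl2, 0 °C → rt; then Dess–Martin periodinane, NaHCO3, CH2Cl2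
Reagents that add atoms: tert-butyl hydroperoxide CC(C)(C)OO (terminal source of the new oxygen, delivered through selenium dioxide O=[Se]=O)
Why: Selenium dioxide allylic oxidation (ene reaction, then [2,3]-sigmatropic shift) attacks the methyl of the only 1,1-disubstituted alkene, the vinyl group having no allylic hydrogen and the second isopropenyl still being masked, and the Dess–Martin stage carries the allylic alcohol on to the enal.

**Step 12**
Reactants: 15 silyloxy enal
Product: 16 2-[(1S,3S,4R)-4-ethenyl-3-(2-hydroxypropan-2-yl)-4-methylcyclohexyl]prop-2-enal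
Conditions: HF·pyridine, THF, 0 °C → rt
Reagents that add atoms: none
Why: Fluoride-driven desilylation frees the tertiary alcohol under mildly acidic conditions that the enal and the alkenes tolerate.

**Step 13**
Reactants: 16 hydroxy enal
Product: 17 2-[(1S,3R,4R)-4-ethenyl-4-methyl-3-(prop-1-en-2-yl)cyclohexyl]prop-2-enal
Conditions: Burgess reagent, toluene, 50 °C
Reagents that add atoms: none
Why: Burgess dehydration (syn-elimination of the sulfamate ester) should take a methyl hydrogen and give the isopropenyl group, because the ring hydrogen at C5′ is shielded by the quaternary C10′ and a tetrasubstituted alkene there would be strained.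

**Step 14**
Reactants: 18 isoalantolactone
Product: 20 4-oxo-15-nor-5αH-eudesm-11(13)-en-12,8β-olide (trans-fused nor-ketone), via ozonide 19 (not isolated)
Conditions: O3 (1 equiv, Sudan Red 7B end point), CH2Cl2, −78 °C; then Me2S, −78 °C → rt
Reagents that add atoms: ozone [O-][O+]=O
Why: Ozonolysis with one equivalent of ozone should cleave the electron-rich 1,1-dialkyl C4=C15 alkene well before the electron-poor conjugated methylene of the lactone, and it makes C5 an enolisable position.

**Step 15**
Reactants: 20 trans-fused nor-ketone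
Product: 21 4-oxo-15-nor-5βH-eudesm-11(13)-en-12,8β-olide (cis-fused nor-ketone)
Conditions: p-TsOH·H2O (0.2 equiv), toluene, 60 °C; recovered 20 resubmitted
Reagents that add atoms: none
Why: Acid-catalysed enolisation equilibrates C5, and the cis-fused ketone should be favoured because ring flipping of the cis-decalin removes the syn-axial clash between the C10 methyl and the axial C8–O bond that the rigid trans-decalin must keep, the acid being compatible with the methylene lactone, which alkoxide bases would attack.

**Step 16**
Reactants: 21 cis-fused nor-ketone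
Product: 22 5-epi-isoalantolactone, (3aR,4aR,8aR,9aR)-8a-methyl-3,5-dimethylidenedecahydronaphtho[2,3-b]furan-2(3H)-one
Conditions: Zn, CH2Br2, TiCl4, THF, 0 °C; then 21, CH2Cl2, 0 °C → rt
Reagents that add atoms: dibromomethane BrCBr
Why: Takai–Lombardo methylenation uses a non-basic geminal dimetal reagent that converts the ketone into the exocyclic alkene without epimerising C5 and without attacking the lactone or its conjugated alkene.

**Step 17**
Reactants: 17 elemane enal; 22 5-epi-isoalantolactone
Product: 23 CNP0353330.1 (target; spiro dihydropyran with the ring oxygen on C11 on the face of H7 and H8, C11 R)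
Conditions: 22 (3 equiv), BHT (cat.), toluene (concentrated), 120 °C, sealed tube; excess 22 recovered
Reagents that add atoms: none
Why: In this thermal oxa-Diels–Alder reaction of the acrolein-dimerisation type, the enal acts as the 1-oxadiene and the methylene lactone as the 2π partner, so oxygen bonds to the carbonyl-bearing C11 and C13′ to C13; approach on the convex face of the cis-fused lactone (the side of H7 and H8) should set C11, and the excess of 22 holds back self-dimerisation of 17.

**Compound list**
1 | geraniol | CC(C)=CCC/C(C)=C/CO | starting material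
2 | 3-(benzyloxy)propanoic acid | OC(=O)CCOCc1ccccc1 | starting material
3 | (2E)-3,7-dimethylocta-2,6-dien-1-yl 3-(benzyloxy)propanoate | CC(C)=CCC/C(C)=C/COC(=O)CCOCc1ccccc1 | intermediate
4 | boron ketene acetal of 3 (CH2OBn cis to O–B, (4S,5S)-diazaborolidin-2-yl on oxygen) | CC(C)=CCC/C(C)=C/CO/C(OB1N(S(=O)(=O)c2cc(cc(c2)C(F)(F)F)C(F)(F)F)[C@@H](c2ccccc2)[C@H](c2ccccc2)N1S(=O)(=O)c1cc(cc(c1)C(F)(F)F)C(F)(F)F)=C/COCc1ccccc1 | intermediate
5 | (2R,3R)-2-[(benzyloxy)methyl]-3-ethenyl-3,7-dimethyloct-6-enoic acid | CC(C)=CCC[C@](C)(C=C)[C@H](COCc1ccccc1)C(=O)O | intermediate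
6 | methyl (2R,3R)-2-[(benzyloxy)methyl]-3-ethenyl-3,7-dimethyloct-6-enoate | CC(C)=CCC[C@](C)(C=C)[C@H](COCc1ccccc1)C(=O)OC | intermediate
7 | (3R,4R)-3-[(benzyloxy)methyl]-4-ethenyl-2,4,8-trimethylnon-7-en-2-ol | CC(C)=CCC[C@](C)(C=C)[C@H](COCc1ccccc1)C(C)(C)O | intermediate
8 | {[(3R,4R)-3-[(benzyloxy)methyl]-4-ethenyl-2,4,8-trimethylnon-7-en-2-yl]oxy}triethylsilane | CC(C)=CCC[C@](C)(C=C)[C@H](COCc1ccccc1)C(C)(C)O[Si](CC)(CC)CC | intermediate
9 | (2R,3R)-3-ethenyl-3,7-dimethyl-2-[2-(triethylsilyloxy)propan-2-yl]oct-6-en-1-ol | CC(C)=CCC[C@](C)(C=C)[C@H](CO)C(C)(C)O[Si](CC)(CC)CC | intermediate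
10 | (2S,3R)-3-ethenyl-3,7-dimethyl-2-[2-(triethylsilyloxy)propan-2-yl]oct-6-enal | CC(C)=CCC[C@](C)(C=C)[C@H](C=O)C(C)(C)O[Si](CC)(CC)CC | intermediate
11 | (1R,2R,3R,6R)-3-ethenyl-3-methyl-6-(prop-1-en-2-yl)-2-[2-(triethylsilyloxy)propan-2-yl]cyclohexan-1-ol | C=C[C@@]1(C)CC[C@H](C(C)=C)[C@@H](O)[C@@H]1C(C)(C)O[Si](CC)(CC)CC | intermediate
12 | O-phenyl thionocarbonate of 11 | C=C[C@@]1(C)CC[C@H](C(C)=C)[C@@H](OC(=S)Oc2ccccc2)[C@@H]1C(C)(C)O[Si](CC)(CC)CC | intermediate
13 | triethyl({2-[(1S,2R,5S)-2-ethenyl-2-methyl-5-(prop-1-en-2-yl)cyclohexyl]propan-2-yl}oxy)silane | C=C[C@@]1(C)CC[C@H](C(C)=C)C[C@@H]1C(C)(C)O[Si](CC)(CC)CC | intermediate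
14 | 2-[(1S,3S,4R)-4-ethenyl-4-methyl-3-[2-(triethylsilyloxy)propan-2-yl]cyclohexyl]prop-2-en-1-ol | C=C[C@@]1(C)CC[C@H](C(=C)CO)C[C@@H]1C(C)(C)O[Si](CC)(CC)CC | intermediate
15 | 2-[(1S,3S,4R)-4-ethenyl-4-methyl-3-[2-(triethylsilyloxy)propan-2-yl]cyclohexyl]prop-2-enal | C=C[C@@]1(C)CC[C@H](C(=C)C=O)C[C@@H]1C(C)(C)O[Si](CC)(CC)CC | intermediate
16 | 2-[(1S,3S,4R)-4-ethenyl-3-(2-hydroxypropan-2-yl)-4-methylcyclohexyl]prop-2-enal | C=C[C@@]1(C)CC[C@H](C(=C)C=O)C[C@@H]1C(C)(C)O | intermediate
17 | 2-[(1S,3R,4R)-4-ethenyl-4-methyl-3-(prop-1-en-2-yl)cyclohexyl]prop-2-enal | C=C[C@@]1(C)CC[C@H](C(=C)C=O)C[C@@H]1C(=C)C | intermediate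
18 | isoalantolactone | C=C1C(=O)O[C@@H]2C[C@@]3(C)CCCC(=C)[C@@H]3C[C@@H]21 | starting material
19 | ozonide (spiro 1,2,4-trioxolane at C4) of isoalantolactone | C=C1C(=O)O[C@@H]2C[C@@]3(C)CCCC4(OCOO4)[C@@H]3C[C@@H]21 | intermediate
20 | 4-oxo-15-nor-5αH-eudesm-11(13)-en-12,8β-olide (trans-fused) | C=C1C(=O)O[C@@H]2C[C@@]3(C)CCCC(=O)[C@@H]3C[C@@H]21 | intermediate
21 | 4-oxo-15-nor-5βH-eudesm-11(13)-en-12,8β-olide (cis-fused) | C=C1C(=O)O[C@@H]2C[C@@]3(C)CCCC(=O)[C@H]3C[C@@H]21 | intermediate
22 | 5-epi-isoalantolactone (5βH-eudesma-4(15),11(13)-dien-12,8β-olide) | C=C1C(=O)O[C@@H]2C[C@@]3(C)CCCC(=C)[C@H]3C[C@@H]21 | intermediate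
23 | CNP0353330.1 | C=C[C@@]1(C)CC[C@H](C2=CO[C@@]3(CC2)C(=O)O[C@@H]2C[C@@]4(C)CCCC(=C)[C@H]4C[C@@H]23)C[C@@H]1C(=C)C | target

**Step count**
Total: 17 steps. Longest linear sequence: 14 steps (steps 1–13 and 17).

**Steps most likely to fail**

Step 17 (oxa-Diels–Alder union). Self-dimerisation of enal 17, thermal oligomerisation of either partner, or weak facial discrimination at C11 may outrun the cross-cycloaddition. The fallback sets out from 17 and builds the same ring bond by bond. Conjugate addition of benzeneselenol (PhSeSePh, NaBH4, EtOH, then AcOH) should give the 3-(phenylselanyl) aldehyde F1, which is masked (HC(OMe)3, PPTS, MeOH) as the dimethyl acetal F2. Bu3SnH and AIBN in benzene at 80 °C in the presence of 22 generate the primary C13′ radical, whose Giese addition to the methylene lactone forms C13′–C13 and gives the 11,13-dihydro lactone F3. Deprotonation (KHMDS, THF, −78 °C) and oxidation of the lactone enolate with 3-phenyl-2-(phenylsulfonyl)oxaziridine on the convex face gives the 11-hydroxy lactone F4. Warm PPTS in toluene then exchanges the acetal onto the tertiary hydroxyl and eliminates methanol to the enol ether, which rejoins the route at 23.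

Step 2 (enantioselective Ireland–Claisen rearrangement). Loss of benzyloxide from the β-oxygenated boron enolate, incomplete control of the ketene acetal geometry, or poor enantioselection with this ester may erode the step. The fallback sets out from 3. LDA in THF–DMPU at −78 °C with TBSCl gives the silyl ketene acetal F5 (CH2OBn cis to OSi), which rearranges on warming through the same chair to the racemic silyl ester F6. Aqueous LiOH and acidification give the racemic acid, that is 5 together with its enantiomer F7. Crystallisation with 1-phenylethylamine as a single enantiomer separates the ammonium salt F8 of 5 (the amine enantiomer is chosen so that this salt is the one that crystallises), and acidification rejoins the route at 5.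

Step 8 (carbonyl-ene ring closure). Lewis-acid ionisation or elimination of the tertiary silyl ether beside the aldehyde, or methyl transfer from aluminium to the hindered carbonyl, may compete with ring closure. The fallback sets out from 9 and forms the same C6′–C7′ bond by a radical. I2, PPh3 and imidazole give the primary iodide F9. With Co(dmgH)2(py)Cl (cat.), i-Pr2NEt and blue light in MeCN, the C6′ radical should close 6-exo onto the prenyl alkene through the same chair, and the cobaloxime dehydrogenates the tertiary radical to the isopropenyl group (alkyl Heck-type cyclisation). This gives 13 directly, so that 10, 11 and 12 are bypassed and the route is rejoined at 13.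

**Further compounds**
F1 | step 17 | 2-[(1S,3R,4R)-4-ethenyl-4-methyl-3-(prop-1-en-2-yl)cyclohexyl]-3-(phenylselanyl)propanal (both C11′ epimers) | C=C[C@@]1(C)CC[C@H](C(C[Se]c2ccccc2)C=O)C[C@@H]1C(=C)C
F2 | step 17 | dimethyl acetal of F1 | C=C[C@@]1(C)CC[C@H](C(C[Se]c2ccccc2)C(OC)OC)C[C@@H]1C(=C)C
F3 | step 17 | 11,13-dihydro lactone carrying the C13–C13′ bond and the dimethyl acetal (C11 and C11′ epimers) | C=C[C@@]1(C)CC[C@H](C(CCC3C(=O)O[C@@H]2C[C@@]4(C)CCCC(=C)[C@H]4C[C@@H]23)C(OC)OC)C[C@@H]1C(=C)C
F4 | step 17 | 11-hydroxy lactone (hydroxyl on the face of H7 and H8) carrying the dimethyl acetal | C=C[C@@]1(C)CC[C@H](C(CC[C@]3(O)C(=O)O[C@@H]2C[C@@]4(C)CCCC(=C)[C@H]4C[C@@H]23)C(OC)OC)C[C@@H]1C(=C)C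
F5 | step 2 | tert-butyldimethylsilyl ketene acetal of 3 (CH2OBn cis to OSi) | CC(C)=CCC/C(C)=C/CO/C(O[Si](C)(C)C(C)(C)C)=C/COCc1ccccc1
F6 | step 2 | tert-butyldimethylsilyl ester of the racemic Claisen acid (one enantiomer drawn) | CC(C)=CCC[C@](C)(C=C)[C@H](COCc1ccccc1)C(=O)O[Si](C)(C)C(C)(C)C
F7 | step 2 | (2S,3S)-2-[(benzyloxy)methyl]-3-ethenyl-3,7-dimethyloct-6-enoic acid (enantiomer of 5, second component of the racemic acid) | CC(C)=CCC[C@@](C)(C=C)[C@@H](COCc1ccccc1)C(=O)O
F8 | step 2 | 1-phenylethanaminium salt of 5 (the SMILES omits the configuration of the amine) | CC(C)=CCC[C@](C)(C=C)[C@H](COCc1ccccc1)C(=O)[O-].CC([NH3+])c1ccccc1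
F9 | step 8 | triethyl{[(3S,4R)-4-ethenyl-3-(iodomethyl)-2,4,8-trimethylnon-7-en-2-yl]oxy}silane | CC(C)=CCC[C@](C)(C=C)[C@H](CI)C(C)(C)O[Si](CC)(CC)CC
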